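## Structural features

The target is a 2,3-dihydro-1-benzofuran in which benzene ring A (C3a, C4 to C7, C7a) is fused to dihydrofuran ring B (O1, C2, C3, C3a, C7a); ring A carries an acetyl group at C5 and, ortho to it and para to C3a, a hydroxyl at C6 that is hydrogen-bonded to the ketone. C2 bears a prop-1-en-2-yl group and C3 an acyloxy group, and these two neighbouring stereocentres are (2S,3R), that is trans across the C2–C3 bond. The acyl group is (Z)-2-(acetoxymethyl)but-2-enoyl, an angelate-type residue whose β-methyl lies cis to the carbonyl (the less stable geometry) and whose allylic acetate makes the enoate an SN2′ acceptor. The C3–O bond is the weak point: it is benzylic, supported by O1 (ortho) and by the C6 oxygen (para), and loss of the carboxylate together with the hydrogen at C2 would give the aromatic 2-isopropenylbenzofuran; the Z-enoate isomerises when the acid is activated as an acyl donor, and the two alkenes rule out hydrogenolysis. The real difficulty is therefore to set C2 and C3 in one absolute sense and to attach the hindered Z-acid at C3 without elimination or double-bond isomerisation. The key step exploits that C2 is bonded to O1, to C3 and to a 1-methylvinyl group: this pattern arises when the oxygen-bearing carbon of an O-allenyl salicylaldehyde is joined to the formyl carbon (C2–C3, closing ring B) while a methyl group is delivered to the central allene carbon.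

## Logic of the disconnections

23 back to 21 (through 22): the O6–CH2 acetal bond is cut. The C6 oxygen must stay masked through two base steps, the nickel step and the Mitsunobu step, where a free para-hydroxyl would open a quinone-methide path at C3. Nothing is gained in the skeleton. The demand on the forward step is cleavage without ionising the C3–O bond, so a nearly neutral silyl triflate/2,2′-bipyridyl exchange is preferred to aqueous acid.

21 back to 19 and 20, then 19 back to 18: the acetate O–acyl bond and then the O–Si bond are cut. The allylic acetate could not survive the saponification that frees 17 and would make 17 an SN2′ acceptor for triphenylphosphine, so the hydroxymethyl group travels as a silyl ether. The forward steps must use buffered fluoride and a mild acylation that leave the C3 ester alone.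

18 back to 11 and 17: the C3–O bond (alkyl–oxygen) is cut. The ring-forming step delivers the cis alcohol, so the ester must be made with inversion. Activating the alcohol rather than the acid also protects the Z-alkene of 17. The gain is a convergent union of two fragments; the demand is that SN2 displacement outruns elimination to the benzofuran.

11 back to 9 and 10: the C2–C3 bond and the bond between the vinyl carbon and its methyl group are cut. This removes ring B, both stereocentres and the isopropenyl group at once and leads to an achiral, planar aldehyde. The forward step must choose the aldehyde over the ketone, close the five-membered ring, give the cis relationship and select one aldehyde face.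

9 back to 7 (through 8): the allenyl ether is traced to the propargyl ether by a prototropic shift, and the acetyl group to a 1-ethoxyvinyl group. An aryl methyl ketone and an aryl aldehyde in the same flask with KOtBu would condense, so the ketone has to stay masked through the base step. The forward demand is a hydrolysis that removes the α-ethoxystyrene and spares the allenyl ether.

7 back to 5 and 6: the ether bond between the future O1 and the future C2 is cut. This is a plain phenol alkylation; the only demand is that the chelated phenol reacts in the presence of aldehyde and enol ether.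

5 back to 3 and 4: the aryl–carbon bond at C5 is cut. The bromine marks the position of the acetyl group from the start and the coupling product is already the masked ketone. The forward step must not protonate the stannane or the enol ether.

3 back to 1 and 2: the O–CH2 bond on the future O6 is cut. The forward step must distinguish the two phenols, which the hydrogen bond of the other hydroxyl to the aldehyde provides.

17 back to 16, 16 back to 14 and 15, 14 back to 12 and 13: the ester O–CH3 bond, the C=C bond and the bond from the α-carbon to the CH2O carbon are cut in turn. The trisubstituted Z-alkene is the only stereochemical element and is placed on an olefination that is Z-selective by design; the hydroxymethyl carbon enters as a silyl-protected chloromethyl ether. The demands are C-alkylation of the phosphonate anion and kinetic control in the olefination.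

## Other disconnections considered

Alternative 1: The cut is the O1–C2 bond of ring B together with a methyl C–H bond. Backwards, O1 returns to the carbon that becomes the isopropenyl carbon, which turns ring B into the pyran ring of the trans-(3S,4R) 2,2-dimethylchromanol ester A2. Forward, triflation of the free C3 hydroxyl of A2 (Tf2O, 2,6-lutidine) would let the ring oxygen, antiperiplanar to the equatorial leaving group, displace it with inversion; the bridged oxonium ion opens at the tertiary carbon and loses a methyl proton, giving A1, the 6-O-triisopropylsilyl ether of 23.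
- In favour: A2 traces back to the chromene A3, which belongs to the substrate class best suited to Jacobsen–Katsuki epoxidation. On enantiocontrol this alternative is the better plan, since step 5 relies on ligand control that is untested for its substrate. Anti opening of the epoxide by a carboxylic acid would install the ester already trans, so no inversion at C3 is needed (also better), and the final fluoride cleavage of an aryl silyl ether is gentler than step 12 (better).
- Against here: O1 is para to the acetyl group and so a weak migrating donor; the trans ester carbonyl is equally well placed to participate and form a dioxolanium ion; methyl or hydride shift and elimination towards a chromene would compete; the linear chromene A3 must be built regioselectively. The uncertain step would also come last, on the fully elaborated ester, whereas step 5 is tried on an intermediate four steps from purchase.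
- Comparison: mechanistically a conformation-steered cationic rearrangement stands against a ligand-steered organometallic cyclisation; structurally the isopropenyl group arises by breaking up a gem-dimethyl unit rather than by building it. Step economy should be about equal.

Alternative 2: The cut is the aryl ether bond O1–C7a. Forward, KOtBu would convert the C2 hydroxyl of the anti (1R,2S) diol A5 into an alkoxide that displaces the fluoride para to the acetyl group by addition–elimination (five-membered closure), giving the fluoro alcohol A4.
- In favour: the acetyl group activates exactly the carbon that must be attacked, no stereocentre is touched, and A4 already has the trans 3-hydroxyl, so the side chain could be attached with retention. The ring closure itself should be at least as dependable as step 5, and the absence of an inversion is a point on which it is better.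
- Against here: both stereocentres have to be made beforehand in an open chain, and the required relationship is anti, which a syn dihydroxylation of an E-alkene does not give. The base meets an enolisable methyl ketone. The second fluoride, ortho to the acetyl group, is also activated and must later be exchanged for oxygen by a second substitution on a more sensitive molecule.
- Comparison: the chosen plan creates C2, C3 and ring B together from an achiral substrate at the price of unproven stereocontrol; this alternative moves stereocontrol into conventional but longer chemistry, so its step economy is worse.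

Alternative 3: The cut is the C3a–C3 bond. Forward, CrCl2 with catalytic NiCl2 would turn the aryl iodide of the aldehyde A7 into an arylchromium species (nickel inserts into the C–I bond and passes the aryl group to chromium) that adds to the tethered aldehyde in a five-membered closure, giving the diol A6 with the new C3 carbinol.
- In favour: organochromium reagents add to aldehydes and ignore aryl ketones and free phenols, so no phenol protection would be needed and the endgame would shrink to one esterification with retention. On chemoselectivity and step economy this alternative is the equal or the better of the chosen plan.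
- Against here: A7 is an α-aryloxy β,γ-unsaturated aldehyde whose C2–H is both α to the carbonyl and allylic, so loss of configuration and migration of the double bond into conjugation threaten before the key step. The C3 configuration would rest on 1,2-induction from C2 of unknown sense. Low-valent nickel can ionise the allylic aryl ether, and the chromium salt is needed in excess.
- Comparison: in the chosen plan C2 is never a stereocentre next to a carbonyl group and both centres arise together in one metallacycle; here the ring closure is the simpler organometallic event, but its precursor is the fragile compound.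

Key step: step 5

Assumption (remark on the chemistry): the sense of induction of the chiral ligand in step 5 cannot be predicted; the enantiomer of the ligand that delivers the (3S) carbinol is taken.

## Route

Step 1
Reactants: 1 5-bromo-2,4-dihydroxybenzaldehyde; 2 chloromethyl methyl ether
Product: 3 5-bromo-2-hydroxy-4-(methoxymethoxy)benzaldehyde
Conditions: K2CO3 (1.1 equiv), 2 (1.05 equiv), acetone, 0 °C to rt
Reagents that add atoms: chloromethyl methyl ether (2), COCCl
Why: Williamson-type O-alkylation: the 2-hydroxyl is held in a hydrogen bond to the formyl group, so the free and more acidic 4-hydroxyl (para to the aldehyde, ortho to bromine) should react first when one equivalent of 2 is used. No stereocentre is formed.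

Step 2
Reactants: 3 5-bromo-2-hydroxy-4-(methoxymethoxy)benzaldehyde; 4 tributyl(1-ethoxyvinyl)stannane
Product: 5 5-(1-ethoxyvinyl)-2-hydroxy-4-(methoxymethoxy)benzaldehyde
Conditions: Pd(PPh3)4 (5 mol%), CuI (10 mol%), CsF (2 equiv), DMF, 50 °C; pH 7 work-up, basic alumina
Reagents that add atoms: tributyl(1-ethoxyvinyl)stannane (4), CCCC[Sn](CCCC)(CCCC)C(=C)OCC
Why: Stille coupling of the aryl bromide with the α-alkoxyvinylstannane; the fluoride/copper variant runs at low temperature and keeps the phenol as its caesium salt, so neither the stannane nor the enol ether is protonated. The 1-ethoxyvinyl group is deliberately kept as the masked acetyl group for the base steps that follow.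

Step 3
Reactants: 5 5-(1-ethoxyvinyl)-2-hydroxy-4-(methoxymethoxy)benzaldehyde; 6 propargyl bromide
Product: 7 5-(1-ethoxyvinyl)-4-(methoxymethoxy)-2-(prop-2-yn-1-yloxy)benzaldehyde
Conditions: K2CO3, DMF, rt
Reagents that add atoms: propargyl bromide (6), C#CCBr
Why: Williamson etherification of the remaining chelated phenol, routine for salicylaldehydes; aldehyde, enol ether and acetal are inert to carbonate.

Step 4
Reactants: 7 5-(1-ethoxyvinyl)-4-(methoxymethoxy)-2-(prop-2-yn-1-yloxy)benzaldehyde
Product: 9 5-acetyl-4-(methoxymethoxy)-2-(propa-1,2-dien-1-yloxy)benzaldehyde, via allenyl ether 8 (not isolated)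
Conditions: KOtBu (0.3 equiv), THF, −20 to 0 °C; then aqueous citrate buffer (pH 3), 0 °C
Reagents that add atoms: water, O
Why: Base-catalysed propargyl-to-allenyl ether isomerisation (prototropic shift) with substoichiometric KOtBu at low temperature, stopped before the 1-propynyl ether forms; no enolisable ketone is present, so Claisen–Schmidt condensation with the aldehyde is excluded. In the buffered quench the α-ethoxystyrene, which protonates to a donor-stabilised benzylic oxocarbenium ion, should hydrolyse far faster than the allenyl ether on its electron-poor aryloxy group or the aryl acetal, giving the ketone of 9.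

Step 5
Reactants: 9 5-acetyl-4-(methoxymethoxy)-2-(propa-1,2-dien-1-yloxy)benzaldehyde; 10 dimethylzinc
Product: 11 1-[(2S,3S)-3-hydroxy-6-(methoxymethoxy)-2-(prop-1-en-2-yl)-2,3-dihydro-1-benzofuran-5-yl]ethanone (cis)
Conditions: Ni(cod)2 (10 mol%), chiral monodentate spirobiindane phosphoramidite (for example SIPHOS-PE, 12 mol%) of the handedness that delivers the (3S) carbinol, Zn(CH3)2 (2.5 equiv), THF, 0 °C, slow addition of 9; then sat. aq. NH4Cl
Reagents that add atoms: dimethylzinc (10), C[Zn]C
Why: Proposed new method: zerovalent nickel carrying the chiral ligand should bind the aldehyde and the oxygen-substituted C=C bond of the allene of 9 and couple them oxidatively, forming the C2–C3 bond and an oxanickelacyclopentane in which nickel is σ-bound to the former central allene carbon as an alkenyl group with an exocyclic CH2; methyl transfer from 10 to nickel (zinc taking the alkoxide) and C–C reductive elimination then place the methyl group on that carbon and release the methylzinc alkoxide of 11 and the catalyst. The closest known reaction type is the nickel/organozinc alkylative cyclisation of carbon-tethered allenyl aldehydes to cis-2-(1-alkylvinyl)cycloalkanols, and its use on an aryloxyallene under ligand-based enantiocontrol is the untested extension. Ring B closes in a 5-exo mode, with both the C=O bond and the reacting C=C bond outside the new ring, because the three-atom tether (C3a, C7a, O1) makes closure through the central allene carbon a strained six-membered endo path. C3 is set by the aldehyde face that the ligand-bound nickel selects (ligand control), and C2 is set relative to C3 by the cis fusion of ring B to the metallacycle, so that the C3 oxygen and the 2-propenyl group end up cis, (2S,3S). The step needs chemoselectivity for the aldehyde over the aryl ketone, secured because the ketone is less electrophilic and cannot reach the allene within the molecule, and methyl transfer without reduction, secured because a methyl group has no β-hydrogen. Slow addition of 9 to the catalyst and 10 at 0 °C should keep direct methyl addition to the aldehyde and allene oligomerisation in the background. The electron-poor aryloxy group (para-acetyl, ortho-formyl) should also lower the tendency of nickel to cleave the allenyl C–O bond.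

Step 6
Reactants: 12 methyl bis(2,2,2-trifluoroethyl)phosphonoacetate; 13 (chloromethoxy)triisopropylsilane [(triisopropylsiloxy)methyl chloride]
Product: 14 methyl 2-[bis(2,2,2-trifluoroethoxy)phosphoryl]-3-[(triisopropylsilyl)oxy]propanoate (racemic)
Conditions: NaH (1.0 equiv), THF, 0 °C; then 13 (1.0 equiv), 0 °C to rt
Reagents that add atoms: (chloromethoxy)triisopropylsilane (13), CC(C)[Si](OCCl)(C(C)C)C(C)C
Why: C-alkylation of the stabilised phosphonoacetate carbanion by a reactive α-chloro ether; one equivalent each of base and electrophile limits double alkylation. The new stereocentre is racemic and is destroyed in step 7.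

Step 7
Reactants: 14 methyl 2-[bis(2,2,2-trifluoroethoxy)phosphoryl]-3-[(triisopropylsilyl)oxy]propanoate; 15 acetaldehyde
Product: 16 methyl (2Z)-2-{[(triisopropylsilyl)oxy]methyl}but-2-enoate
Conditions: KN(SiMe3)2, 18-crown-6, THF, −78 °C; then CH3CHO
Reagents that add atoms: acetaldehyde (15), CC=O
Why: Still–Gennari olefination: the electron-poor bis(trifluoroethyl) phosphonate under dissociating conditions eliminates from the kinetic adduct, which places the aldehyde methyl group cis to the ester, the (Z)-alkene needed. β-Loss of silanolate from the carbanion is reversible and should not compete with addition to acetaldehyde at −78 °C.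

Step 8
Reactants: 16 methyl (2Z)-2-{[(triisopropylsilyl)oxy]methyl}but-2-enoate
Product: 17 (2Z)-2-{[(triisopropylsilyl)oxy]methyl}but-2-enoic acid
Conditions: LiOH, THF/H2O, 0 °C to rt; then 1 M HCl to pH 4
Reagents that add atoms: lithium hydroxide, [Li+].[OH-]
Why: Saponification of the methyl ester; the primary triisopropylsilyl ether is stable to hydroxide and to brief cold dilute acid, and the low temperature should leave the Z-alkene unchanged.

Step 9
Reactants: 11 1-[(2S,3S)-3-hydroxy-6-(methoxymethoxy)-2-(prop-1-en-2-yl)-2,3-dihydro-1-benzofuran-5-yl]ethanone; 17 (2Z)-2-{[(triisopropylsilyl)oxy]methyl}but-2-enoic acid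
Product: 18 (2S,3R)-5-acetyl-6-(methoxymethoxy)-2-(prop-1-en-2-yl)-2,3-dihydro-1-benzofuran-3-yl (2Z)-2-{[(triisopropylsilyl)oxy]methyl}but-2-enoate (trans)
Conditions: PPh3, DIAD, toluene, 0 °C to rt
Reagents that add atoms: (2Z)-2-{[(triisopropylsilyl)oxy]methyl}but-2-enoic acid (17), OC(=O)/C(=C\C)CO[Si](C(C)C)(C(C)C)C(C)C
Why: Mitsunobu esterification: the C3 hydroxyl is activated as an alkoxyphosphonium ion and displaced by the carboxylate of 17 in an SN2 step from the face anti to the 2-propenyl group, so C3 is inverted from S to R and the trans ester results. Because the alcohol and not the acid is activated, the Z-enoate cannot isomerise through an acyl-activated intermediate.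

Step 10
Reactants: 18 (2S,3R)-5-acetyl-6-(methoxymethoxy)-2-(prop-1-en-2-yl)-2,3-dihydro-1-benzofuran-3-yl (2Z)-2-{[(triisopropylsilyl)oxy]methyl}but-2-enoate
Product: 19 (2S,3R)-5-acetyl-6-(methoxymethoxy)-2-(prop-1-en-2-yl)-2,3-dihydro-1-benzofuran-3-yl (2Z)-2-(hydroxymethyl)but-2-enoate
Conditions: Bu4NF, AcOH (1 equiv each), THF, 0 °C to rt
Reagents that add atoms: none
Why: Fluoride-mediated cleavage of the primary silyl ether; acetic acid buffers the alkoxide so that the C3 ester is neither cleaved nor eliminated, and the aryl acetal is untouched.

Step 11
Reactants: 19 (2S,3R)-5-acetyl-6-(methoxymethoxy)-2-(prop-1-en-2-yl)-2,3-dihydro-1-benzofuran-3-yl (2Z)-2-(hydroxymethyl)but-2-enoate; 20 acetic anhydride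
Product: 21 (2S,3R)-5-acetyl-6-(methoxymethoxy)-2-(prop-1-en-2-yl)-2,3-dihydro-1-benzofuran-3-yl (2Z)-2-(acetoxymethyl)but-2-enoate
Conditions: Ac2O, pyridine, DMAP (cat.), CH2Cl2, 0 °C
Reagents that add atoms: acetic anhydride (20), CC(=O)OC(C)=O
Why: Standard acylation of a primary allylic alcohol by an anhydride under nucleophilic catalysis; the only free hydroxyl is acetylated and no stereocentre is affected.

Step 12
Reactants: 21 (2S,3R)-5-acetyl-6-(methoxymethoxy)-2-(prop-1-en-2-yl)-2,3-dihydro-1-benzofuran-3-yl (2Z)-2-(acetoxymethyl)but-2-enoate
Product: 23 (2S,3R)-5-acetyl-6-hydroxy-2-(prop-1-en-2-yl)-2,3-dihydro-1-benzofuran-3-yl (2Z)-2-(acetoxymethyl)but-2-enoate, via aryl trimethylsilyl ether 22 (not isolated)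
Conditions: Me3SiOTf, 2,2′-bipyridyl, CH2Cl2, 0 °C; then H2O, rt
Reagents that add atoms: none
Why: Cleavage of an aromatic methoxymethyl ether by silyl triflate in the presence of 2,2′-bipyridyl: the acetal is exchanged for the aryl silyl ether 22 with a pyridinium-bound methoxymethyl unit under nearly neutral conditions, and water then frees the phenol. The buffered medium should spare the acid-labile benzylic C3 ester, the allylic acetate and both stereocentres.

## Compound list

1 | 5-bromo-2,4-dihydroxybenzaldehyde | O=Cc1cc(Br)c(O)cc1O | starting material
2 | chloromethyl methyl ether | COCCl | starting material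
3 | 5-bromo-2-hydroxy-4-(methoxymethoxy)benzaldehyde | O=Cc1cc(Br)c(OCOC)cc1O | intermediate
4 | tributyl(1-ethoxyvinyl)stannane | CCCC[Sn](CCCC)(CCCC)C(=C)OCC | starting material
5 | 5-(1-ethoxyvinyl)-2-hydroxy-4-(methoxymethoxy)benzaldehyde | C=C(OCC)c1cc(C=O)c(O)cc1OCOC | intermediate
6 | propargyl bromide (3-bromoprop-1-yne) | C#CCBr | starting material
7 | 5-(1-ethoxyvinyl)-4-(methoxymethoxy)-2-(prop-2-yn-1-yloxy)benzaldehyde | C#CCOc1cc(OCOC)c(C(=C)OCC)cc1C=O | intermediate
8 | 5-(1-ethoxyvinyl)-4-(methoxymethoxy)-2-(propa-1,2-dien-1-yloxy)benzaldehyde | C=C=COc1cc(OCOC)c(C(=C)OCC)cc1C=O | intermediate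
9 | 5-acetyl-4-(methoxymethoxy)-2-(propa-1,2-dien-1-yloxy)benzaldehyde | C=C=COc1cc(OCOC)c(C(C)=O)cc1C=O | intermediate
10 | dimethylzinc | C[Zn]C | starting material
11 | 1-[(2S,3S)-3-hydroxy-6-(methoxymethoxy)-2-(prop-1-en-2-yl)-2,3-dihydro-1-benzofuran-5-yl]ethanone | C=C(C)[C@@H]1Oc2cc(OCOC)c(C(C)=O)cc2[C@@H]1O | intermediate
12 | methyl bis(2,2,2-trifluoroethyl)phosphonoacetate | COC(=O)CP(=O)(OCC(F)(F)F)OCC(F)(F)F | starting material
13 | (chloromethoxy)triisopropylsilane | CC(C)[Si](OCCl)(C(C)C)C(C)C | starting material
14 | methyl 2-[bis(2,2,2-trifluoroethoxy)phosphoryl]-3-[(triisopropylsilyl)oxy]propanoate (racemic) | COC(=O)C(CO[Si](C(C)C)(C(C)C)C(C)C)P(=O)(OCC(F)(F)F)OCC(F)(F)F | intermediate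
15 | acetaldehyde | CC=O | starting material
16 | methyl (2Z)-2-{[(triisopropylsilyl)oxy]methyl}but-2-enoate | COC(=O)/C(=C\C)CO[Si](C(C)C)(C(C)C)C(C)C | intermediate
17 | (2Z)-2-{[(triisopropylsilyl)oxy]methyl}but-2-enoic acid | OC(=O)/C(=C\C)CO[Si](C(C)C)(C(C)C)C(C)C | intermediate
18 | (2S,3R)-5-acetyl-6-(methoxymethoxy)-2-(prop-1-en-2-yl)-2,3-dihydro-1-benzofuran-3-yl (2Z)-2-{[(triisopropylsilyl)oxy]methyl}but-2-enoate | C=C(C)[C@@H]1Oc2cc(OCOC)c(C(C)=O)cc2[C@H]1OC(=O)/C(=C\C)CO[Si](C(C)C)(C(C)C)C(C)C | intermediate
19 | (2S,3R)-5-acetyl-6-(methoxymethoxy)-2-(prop-1-en-2-yl)-2,3-dihydro-1-benzofuran-3-yl (2Z)-2-(hydroxymethyl)but-2-enoate | C=C(C)[C@@H]1Oc2cc(OCOC)c(C(C)=O)cc2[C@H]1OC(=O)/C(=C\C)CO | intermediate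
20 | acetic anhydride | CC(=O)OC(C)=O | starting material
21 | (2S,3R)-5-acetyl-6-(methoxymethoxy)-2-(prop-1-en-2-yl)-2,3-dihydro-1-benzofuran-3-yl (2Z)-2-(acetoxymethyl)but-2-enoate | C=C(C)[C@@H]1Oc2cc(OCOC)c(C(C)=O)cc2[C@H]1OC(=O)/C(=C\C)COC(C)=O | intermediate
22 | (2S,3R)-5-acetyl-2-(prop-1-en-2-yl)-6-[(trimethylsilyl)oxy]-2,3-dihydro-1-benzofuran-3-yl (2Z)-2-(acetoxymethyl)but-2-enoate | C=C(C)[C@@H]1Oc2cc(O[Si](C)(C)C)c(C(C)=O)cc2[C@H]1OC(=O)/C(=C\C)COC(C)=O | intermediate
23 | (2S,3R)-5-acetyl-6-hydroxy-2-(prop-1-en-2-yl)-2,3-dihydro-1-benzofuran-3-yl (2Z)-2-(acetoxymethyl)but-2-enoate (CNP0193314.2) | C=C(C)[C@@H]1Oc2cc(O)c(C(C)=O)cc2[C@H]1OC(=O)/C(=C\C)COC(C)=O | target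

## Step count and least certain steps

Total: 12 steps. Longest linear sequence: 9 steps (steps 1 to 5 and 9 to 12, from 1); the side-chain branch (steps 6 to 8, from 12) joins at step 9.

Step 5 (key step, the only step beyond known chemistry). The most likely failures are: poor facial selectivity at the aldehyde, since no ligand has been matched to an aryloxyallene; ring closure through the central allene carbon, which is the nucleophilic carbon of an enol ether, to a six-membered ring; direct nickel-mediated methyl transfer to the aldehyde; and insertion of nickel into the allenyl C–O bond. The fallback uses known chemistry, sets out from 3 and returns at 11. O-Alkylation of 3 with chloroacetone (K2CO3, acetone, rt, stopped before Rap–Stoermer condensation) should give 5-bromo-4-(methoxymethoxy)-2-(2-oxopropoxy)benzaldehyde F1. A proline-catalysed intramolecular 5-enolexo aldol reaction, with the proline enantiomer that gives the 3S carbinol, should give the cis aldol 1-[(2R,3S)-5-bromo-3-hydroxy-6-(methoxymethoxy)-2,3-dihydro-1-benzofuran-2-yl]ethanone F2; it has the same spatial arrangement as 11, and the C2 descriptor changes only because acetyl outranks C3. Silylation (Et3SiCl, imidazole) should give 1-[(2R,3S)-5-bromo-6-(methoxymethoxy)-3-(triethylsilyloxy)-2,3-dihydro-1-benzofuran-2-yl]ethanone F3. Non-basic Tebbe methylenation with Cp2Ti(μ-Cl)(μ-CH2)AlMe2, chosen because a basic ylide would provoke β-elimination to the benzofuran, should give (2S,3S)-5-bromo-6-(methoxymethoxy)-2-(prop-1-en-2-yl)-3-(triethylsilyloxy)-2,3-dihydro-1-benzofuran F4. Stille coupling with 4 under the conditions of step 2 should give (2S,3S)-5-(1-ethoxyvinyl)-6-(methoxymethoxy)-2-(prop-1-en-2-yl)-3-(triethylsilyloxy)-2,3-dihydro-1-benzofuran F5, which dilute aqueous acid converts into 11 by hydrolysis of the enol ether and the silyl ether.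

Step 4. The most likely failures are addition of the transient oxygen-substituted propargyl/allenyl carbanion to the neighbouring formyl group, over-isomerisation to the 1-propynyl ether, and partial loss of the allenyl ether in the acidic quench. The fallback sets out from 7 and returns at 9, with the aldehyde masked during the base step. Treatment of 7 with HC(OMe)3 and MeOH under pyridinium tosylate catalysis should give 1-(1,1-dimethoxyethyl)-5-(dimethoxymethyl)-2-(methoxymethoxy)-4-(prop-2-yn-1-yloxy)benzene F6, the enol ether ending as the dimethyl ketal. KOtBu in THF should isomerise it to 1-(1,1-dimethoxyethyl)-5-(dimethoxymethyl)-2-(methoxymethoxy)-4-(propa-1,2-dien-1-yloxy)benzene F7. The pH 3 buffer of step 4 then unmasks aldehyde and ketone together, both acetals being far more labile than the allenyl ether, and gives 9.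

Step 9. The most likely failures are elimination of the activated C3 oxygen with the anti hydrogen at C2 to the aromatic benzofuran, and ionisation of the activated benzylic centre with loss of stereochemical fidelity, both favoured by the slow attack of a hindered, weakly acidic carboxylate. The fallback sets out from 11 and returns at 18; it separates inversion from attachment of the valuable acid. Mitsunobu reaction of 11 with the more acidic 4-nitrobenzoic acid should give (2S,3R)-5-acetyl-6-(methoxymethoxy)-2-(prop-1-en-2-yl)-2,3-dihydro-1-benzofuran-3-yl 4-nitrobenzoate F8. Methanolysis (K2CO3, MeOH) should give the trans alcohol 1-[(2S,3R)-3-hydroxy-6-(methoxymethoxy)-2-(prop-1-en-2-yl)-2,3-dihydro-1-benzofuran-5-yl]ethanone F9. Yamaguchi acylation with 17 (2,4,6-trichlorobenzoyl chloride, Et3N, then DMAP), which keeps angelate-type acids Z, then gives 18 with retention.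

Step 12. The most likely failure is ionisation of the benzylic C3–O bond under Lewis-acid activation, leading to loss of the ester and aromatisation. The fallback sets out from 11 and returns at 23; it removes the acetal before the ester exists and finishes with fluoride only. The conditions of step 12 applied to 11 should give 1-[(2S,3S)-3,6-dihydroxy-2-(prop-1-en-2-yl)-2,3-dihydro-1-benzofuran-5-yl]ethanone F10, the C3 hydroxyl being only silylated transiently. Phenol-selective silylation (iPr3SiCl, imidazole, DMF, 0 °C) should give 1-[(2S,3S)-3-hydroxy-2-(prop-1-en-2-yl)-6-(triisopropylsilyloxy)-2,3-dihydro-1-benzofuran-5-yl]ethanone F11. Mitsunobu esterification with 17 should give (2S,3R)-5-acetyl-2-(prop-1-en-2-yl)-6-(triisopropylsilyloxy)-2,3-dihydro-1-benzofuran-3-yl (2Z)-2-{[(triisopropylsilyl)oxy]methyl}but-2-enoate F12. Buffered Bu4NF should remove both silyl groups to give (2S,3R)-5-acetyl-6-hydroxy-2-(prop-1-en-2-yl)-2,3-dihydro-1-benzofuran-3-yl (2Z)-2-(hydroxymethyl)but-2-enoate F13. Acetyl chloride with 2,4,6-collidine at −78 °C should then acetylate the primary alcohol and leave the chelated phenol, giving 23.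

## Further compounds

F1 | step 5 | 5-bromo-4-(methoxymethoxy)-2-(2-oxopropoxy)benzaldehyde | CC(=O)COc1cc(OCOC)c(Br)cc1C=O
F2 | step 5 | 1-[(2R,3S)-5-bromo-3-hydroxy-6-(methoxymethoxy)-2,3-dihydro-1-benzofuran-2-yl]ethanone | CC(=O)[C@@H]1Oc2cc(OCOC)c(Br)cc2[C@@H]1O
F3 | step 5 | 1-[(2R,3S)-5-bromo-6-(methoxymethoxy)-3-(triethylsilyloxy)-2,3-dihydro-1-benzofuran-2-yl]ethanone | CC(=O)[C@@H]1Oc2cc(OCOC)c(Br)cc2[C@@H]1O[Si](CC)(CC)CC
F4 | step 5 | (2S,3S)-5-bromo-6-(methoxymethoxy)-2-(prop-1-en-2-yl)-3-(triethylsilyloxy)-2,3-dihydro-1-benzofuran | C=C(C)[C@@H]1Oc2cc(OCOC)c(Br)cc2[C@@H]1O[Si](CC)(CC)CC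
F5 | step 5 | (2S,3S)-5-(1-ethoxyvinyl)-6-(methoxymethoxy)-2-(prop-1-en-2-yl)-3-(triethylsilyloxy)-2,3-dihydro-1-benzofuran | C=C(C)[C@@H]1Oc2cc(OCOC)c(C(=C)OCC)cc2[C@@H]1O[Si](CC)(CC)CC
F6 | step 4 | 1-(1,1-dimethoxyethyl)-5-(dimethoxymethyl)-2-(methoxymethoxy)-4-(prop-2-yn-1-yloxy)benzene | C#CCOc1cc(OCOC)c(C(C)(OC)OC)cc1C(OC)OC
F7 | step 4 | 1-(1,1-dimethoxyethyl)-5-(dimethoxymethyl)-2-(methoxymethoxy)-4-(propa-1,2-dien-1-yloxy)benzene | C=C=COc1cc(OCOC)c(C(C)(OC)OC)cc1C(OC)OC
F8 | step 9 | (2S,3R)-5-acetyl-6-(methoxymethoxy)-2-(prop-1-en-2-yl)-2,3-dihydro-1-benzofuran-3-yl 4-nitrobenzoate | C=C(C)[C@@H]1Oc2cc(OCOC)c(C(C)=O)cc2[C@H]1OC(=O)c1ccc([N+](=O)[O-])cc1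
F9 | step 9 | 1-[(2S,3R)-3-hydroxy-6-(methoxymethoxy)-2-(prop-1-en-2-yl)-2,3-dihydro-1-benzofuran-5-yl]ethanone | C=C(C)[C@@H]1Oc2cc(OCOC)c(C(C)=O)cc2[C@H]1O
F10 | step 12 | 1-[(2S,3S)-3,6-dihydroxy-2-(prop-1-en-2-yl)-2,3-dihydro-1-benzofuran-5-yl]ethanone | C=C(C)[C@@H]1Oc2cc(O)c(C(C)=O)cc2[C@@H]1O
F11 | step 12 | 1-[(2S,3S)-3-hydroxy-2-(prop-1-en-2-yl)-6-(triisopropylsilyloxy)-2,3-dihydro-1-benzofuran-5-yl]ethanone | C=C(C)[C@@H]1Oc2cc(O[Si](C(C)C)(C(C)C)C(C)C)c(C(C)=O)cc2[C@@H]1O
F12 | step 12 | (2S,3R)-5-acetyl-2-(prop-1-en-2-yl)-6-(triisopropylsilyloxy)-2,3-dihydro-1-benzofuran-3-yl (2Z)-2-{[(triisopropylsilyl)oxy]methyl}but-2-enoate | C=C(C)[C@@H]1Oc2cc(O[Si](C(C)C)(C(C)C)C(C)C)c(C(C)=O)cc2[C@H]1OC(=O)/C(=C\C)CO[Si](C(C)C)(C(C)C)C(C)C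
F13 | step 12 | (2S,3R)-5-acetyl-6-hydroxy-2-(prop-1-en-2-yl)-2,3-dihydro-1-benzofuran-3-yl (2Z)-2-(hydroxymethyl)but-2-enoate | C=C(C)[C@@H]1Oc2cc(O)c(C(C)=O)cc2[C@H]1OC(=O)/C(=C\C)CO
A1 | alternative 1 | (2S,3R)-5-acetyl-2-(prop-1-en-2-yl)-6-(triisopropylsilyloxy)-2,3-dihydro-1-benzofuran-3-yl (2Z)-2-(acetoxymethyl)but-2-enoate | C=C(C)[C@@H]1Oc2cc(O[Si](C(C)C)(C(C)C)C(C)C)c(C(C)=O)cc2[C@H]1OC(=O)/C(=C\C)COC(C)=O
A2 | alternative 1 | (3S,4R)-6-acetyl-3-hydroxy-2,2-dimethyl-7-(triisopropylsilyloxy)-3,4-dihydro-2H-chromen-4-yl (2Z)-2-(acetoxymethyl)but-2-enoate | CC1(C)Oc2cc(O[Si](C(C)C)(C(C)C)C(C)C)c(C(C)=O)cc2[C@@H](OC(=O)/C(=C\C)COC(C)=O)[C@@H]1O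
A3 | alternative 1 | 1-[2,2-dimethyl-7-(triisopropylsilyloxy)-2H-chromen-6-yl]ethanone | CC(=O)c1cc2C=CC(C)(C)Oc2cc1O[Si](C(C)C)(C(C)C)C(C)C
A4 | alternative 2 | 1-[(2S,3R)-6-fluoro-3-hydroxy-2-(prop-1-en-2-yl)-2,3-dihydro-1-benzofuran-5-yl]ethanone | C=C(C)[C@@H]1Oc2cc(F)c(C(C)=O)cc2[C@H]1O
A5 | alternative 2 | 1-{2,4-difluoro-5-[(1R,2S)-1,2-dihydroxy-3-methylbut-3-en-1-yl]phenyl}ethanone | C=C(C)[C@H](O)[C@H](O)c1cc(C(C)=O)c(F)cc1F
A6 | alternative 3 | 1-[(2S,3R)-3,6-dihydroxy-2-(prop-1-en-2-yl)-2,3-dihydro-1-benzofuran-5-yl]ethanone | C=C(C)[C@@H]1Oc2cc(O)c(C(C)=O)cc2[C@H]1O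
A7 | alternative 3 | (2S)-2-(4-acetyl-5-hydroxy-2-iodophenoxy)-3-methylbut-3-enal | C=C(C)[C@@H](C=O)Oc1cc(O)c(C(C)=O)cc1I
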